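**Retrosynthetic overview**
1. The free 6-OH comes from a last-step O-debenzylation of the 6-benzyl ether of the 3,7'-biscoumarinyl ether.
2. Key disconnection: C3–C4 (with O1–C2) of the methoxylated pyranone, by a Perkin-type aldol condensation of a salicylaldehyde with (coumarin-7-yloxy)acetic acid. The C3–O–aryl ether arrives with the acid, so no C–O coupling is needed.
3. Acid fragment: umbelliferone and tert-butyl bromoacetate, then acidolysis.
4. Aldehyde fragment: vanillin, then benzyl ether, then Baeyer–Villiger oxidation to the phenol, then ortho-formylation para to OMe.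
5. Ring order: both benzene rings and the unsubstituted pyranone are bought. The substituted pyranone is the only ring built, in the key step.

Assumption: the SMILES has no stereocentre and no acyclic stereogenic double bond, so the target is achiral and no stereocontrol is needed.

**Step 1**
Reactants: 1 umbelliferone (7-hydroxy-2H-chromen-2-one); 2 tert-butyl bromoacetate
Product: 3 tert-butyl 2-[(2-oxo-2H-chromen-7-yl)oxy]acetate
Conditions: K2CO3 (2 equiv), acetone, reflux, 6 h
Reagents that add atoms: none
Why: Williamson ether synthesis, in which the acidic 7-OH is deprotonated by K2CO3 and displaces bromide from the activated primary α-bromo ester (SN2), while this weak base leaves the lactone alone.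

**Step 2**
Reactants: 3 tert-butyl 2-[(2-oxo-2H-chromen-7-yl)oxy]acetate
Product: 4 2-[(2-oxo-2H-chromen-7-yl)oxy]acetic acid
Conditions: TFA/CH2Cl2 (1:1), rt, 3 h; evaporate, triturate with Et2O
Reagents that add atoms: none
Why: Acidolysis of a tert-butyl ester (AAL1, loss of the tert-butyl cation as isobutene) frees the acid without base, so the coumarin lactone never opens.

**Step 3**
Reactants: 5 vanillin (4-hydroxy-3-methoxybenzaldehyde)
Product: 6 4-(benzyloxy)-3-methoxybenzaldehyde
Conditions: BnBr (1.1 equiv), K2CO3 (1.5 equiv), DMF, 60 °C, 3 h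
Reagents that add atoms: benzyl bromide, BrCc1ccccc1
Why: Williamson ether synthesis on the only phenol, which masks the future 6-OH and leaves a single free OH to direct the later formylation.

**Step 4**
Reactants: 6 4-(benzyloxy)-3-methoxybenzaldehyde
Product: 8 4-(benzyloxy)-3-methoxyphenol, via 4-(benzyloxy)-3-methoxyphenyl formate 7 (not isolated)
Conditions: mCPBA (1.3 equiv), CH2Cl2, 0 °C → rt, 12 h; wash (aq Na2SO3, NaHCO3), concentrate; then K2CO3 (0.2 equiv), MeOH, rt, 30 min
Reagents that add atoms: mCPBA (3-chloroperoxybenzoic acid), OOC(=O)c1cccc(Cl)c1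
Why: Baeyer–Villiger (Dakin-type) oxidation, in which the electron-rich aryl group migrates in the Criegee adduct in preference to H to give the labile aryl formate, and base-catalysed methanolysis then cleaves it to the phenol.

**Step 5**
Reactants: 8 4-(benzyloxy)-3-methoxyphenol
Product: 9 5-(benzyloxy)-2-hydroxy-4-methoxybenzaldehyde
Conditions: MgCl2 (anhydrous, 2 equiv), Et3N (4 equiv), (CH2O)n (6 equiv), MeCN, reflux, 4 h; 1 M HCl work-up
Reagents that add atoms: paraformaldehyde (reacts as formaldehyde), C=O
Why: Casnati–Skattebøl ortho-formylation, in which the magnesium phenoxide delivers formaldehyde only ortho to OH, the open site para to OMe wins over the site squeezed between OH and OMe, and a second formaldehyde oxidises the benzylic alkoxide by Oppenauer-type hydride transfer.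

**Step 6 (key step)**
Reactants: 9 5-(benzyloxy)-2-hydroxy-4-methoxybenzaldehyde; 4 2-[(2-oxo-2H-chromen-7-yl)oxy]acetic acid (1.2 equiv)
Product: 12 6-(benzyloxy)-7-methoxy-3-[(2-oxo-2H-chromen-7-yl)oxy]-2H-chromen-2-one, via acetic 2-[(2-oxo-2H-chromen-7-yl)oxy]acetic anhydride 10 (not isolated), via acetic 3-[5-(benzyloxy)-2-hydroxy-4-methoxyphenyl]-3-hydroxy-2-[(2-oxo-2H-chromen-7-yl)oxy]propanoic anhydride 11 (not isolated)
Conditions: Ac2O (10 equiv), Et3N (3 equiv), 120 °C, N2, 12 h; pour into ice-water, filter, wash with aq NaHCO3, recrystallise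
Reagents that add atoms: none
Why: Perkin condensation (Oglialoro variant), in which Ac2O converts 4 into mixed anhydride 10, Et3N enolises its α-CH2 (acidified by the anhydride carbonyl and the aryloxy group), the enolate adds to the aldehyde of 9 in an aldol step to give 11 (drawn as the free alcohol, a diastereomer mixture), and acetylation with E1cB loss of AcOH plus attack of the ortho-phenol on the activated carboxyl closes the aromatic lactone irreversibly, erasing both transient stereocentres.

**Step 7**
Reactants: 12 6-(benzyloxy)-7-methoxy-3-[(2-oxo-2H-chromen-7-yl)oxy]-2H-chromen-2-one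
Product: 13 6-hydroxy-7-methoxy-3-[(2-oxo-2H-chromen-7-yl)oxy]-2H-chromen-2-one (target)
Conditions: BCl3 (1 M in CH2Cl2, 4 equiv), pentamethylbenzene (5 equiv), CH2Cl2, −78 → −30 °C, 1–2 h; MeOH quench, aqueous work-up
Reagents that add atoms: none
Why: Lewis-acid debenzylation with a cation scavenger, in which BCl3 ionises only the benzylic C–O bond at low temperature and pentamethylbenzene traps the benzyl cation by Friedel–Crafts alkylation, so the aryl methyl ether, the aryl enol ether, both lactones and both pyranone C=C bonds (at risk under hydrogenolysis) survive.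

**Compound list**
1 | umbelliferone (7-hydroxy-2H-chromen-2-one) | Oc1ccc2ccc(=O)oc2c1 | starting material
2 | tert-butyl bromoacetate | CC(C)(C)OC(=O)CBr | starting material
3 | tert-butyl 2-[(2-oxo-2H-chromen-7-yl)oxy]acetate | CC(C)(C)OC(=O)COc1ccc2ccc(=O)oc2c1 | intermediate
4 | 2-[(2-oxo-2H-chromen-7-yl)oxy]acetic acid | OC(=O)COc1ccc2ccc(=O)oc2c1 | intermediate
5 | vanillin (4-hydroxy-3-methoxybenzaldehyde) | COc1cc(C=O)ccc1O | starting material
6 | 4-(benzyloxy)-3-methoxybenzaldehyde | COc1cc(C=O)ccc1OCc1ccccc1 | intermediate
7 | 4-(benzyloxy)-3-methoxyphenyl formate | COc1cc(OC=O)ccc1OCc1ccccc1 | intermediate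
8 | 4-(benzyloxy)-3-methoxyphenol | COc1cc(O)ccc1OCc1ccccc1 | intermediate
9 | 5-(benzyloxy)-2-hydroxy-4-methoxybenzaldehyde | COc1cc(O)c(C=O)cc1OCc1ccccc1 | intermediate
10 | acetic 2-[(2-oxo-2H-chromen-7-yl)oxy]acetic anhydride | CC(=O)OC(=O)COc1ccc2ccc(=O)oc2c1 | intermediate
11 | acetic 3-[5-(benzyloxy)-2-hydroxy-4-methoxyphenyl]-3-hydroxy-2-[(2-oxo-2H-chromen-7-yl)oxy]propanoic anhydride (diastereomer mixture) | CC(=O)OC(=O)C(Oc1ccc2ccc(=O)oc2c1)C(O)c1cc(OCc2ccccc2)c(OC)cc1O | intermediate
12 | 6-(benzyloxy)-7-methoxy-3-[(2-oxo-2H-chromen-7-yl)oxy]-2H-chromen-2-one | COc1cc2oc(=O)c(Oc3ccc4ccc(=O)oc4c3)cc2cc1OCc1ccccc1 | intermediate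
13 | 6-hydroxy-7-methoxy-3-[(2-oxo-2H-chromen-7-yl)oxy]-2H-chromen-2-one | COc1cc2oc(=O)c(Oc3ccc4ccc(=O)oc4c3)cc2cc1O | target

**Total step count:** 7 (convergent: steps 1–2 give the acid, steps 3–5 give the aldehyde, steps 6–7 join and deprotect).
**Longest linear sequence:** 5 steps (5 → 6 → 8 → 9 → 12 → 13).

**Three steps most likely to fail**

Step 6 (Perkin condensation). The risks are competing condensation of Ac2O itself, which would give the 3-unsubstituted coumarin, simple O-acetylation of 9, and a moderate yield. The fallback sets out from 4 and 9 and forms the two bonds in the opposite order, in separate operations. EDC·HCl with catalytic DMAP in CH2Cl2 (0 °C → rt) joins them to 4-(benzyloxy)-2-formyl-5-methoxyphenyl 2-[(2-oxo-2H-chromen-7-yl)oxy]acetate F1. No acetyl donor is then present. DBU in MeCN at 60 °C closes the ring by intramolecular aldol condensation and loss of water, and the fallback comes back to the route at 12.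

Step 5 (ortho-formylation). The risks are incomplete conversion and some attack at the site between OH and OMe. The fallback sets out from 8 and replaces phenoxide-directed formylation by electrophilic substitution on a fully protected ring, followed by a chelation-controlled deprotection. BnBr/K2CO3 in DMF gives 1,4-bis(benzyloxy)-2-methoxybenzene F2. Vilsmeier–Haack formylation (POCl3, DMF, 0 → 70 °C, aq NaOAc) attacks the position para to OMe, as in 1,2,4-trialkoxybenzenes, and gives 2,5-bis(benzyloxy)-4-methoxybenzaldehyde F3. MgBr2·OEt2 in toluene/Et2O at reflux removes only the benzyl ether ortho to the aldehyde, through the Mg chelate, and the fallback comes back to the route at 9.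

Step 7 (late debenzylation). The risks are poor solubility of 12 at low temperature and partial loss of the methyl ether if the mixture warms. The fallback sets out from 9 (with 4) and changes the protecting-group plan so that no benzyl ether reaches the biscoumarin stage. H2 (1 atm) over 10% Pd/C in EtOAc gives 2,5-dihydroxy-4-methoxybenzaldehyde F4. The same Ac2O/Et3N condensation with 4 at 120 °C acetylates the 5-OH in situ and gives 7-methoxy-2-oxo-3-[(2-oxo-2H-chromen-7-yl)oxy]-2H-chromen-6-yl acetate F5. Catalytic HCl in MeOH/THF at reflux removes the aryl acetate without harming the lactones or the enol ether, and the fallback comes back to the route at 13.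

**Further compounds**
F1 | step 6 | 4-(benzyloxy)-2-formyl-5-methoxyphenyl 2-[(2-oxo-2H-chromen-7-yl)oxy]acetate | O=Cc1cc(OCc2ccccc2)c(OC)cc1OC(=O)COc1ccc2ccc(=O)oc2c1
F2 | step 5 | 1,4-bis(benzyloxy)-2-methoxybenzene | COc1cc(OCc2ccccc2)ccc1OCc1ccccc1
F3 | step 5 | 2,5-bis(benzyloxy)-4-methoxybenzaldehyde | COc1cc(OCc2ccccc2)c(C=O)cc1OCc1ccccc1
F4 | step 7 | 2,5-dihydroxy-4-methoxybenzaldehyde | COc1cc(O)c(C=O)cc1O
F5 | step 7 | 7-methoxy-2-oxo-3-[(2-oxo-2H-chromen-7-yl)oxy]-2H-chromen-6-yl acetate | COc1cc2oc(=O)c(Oc3ccc4ccc(=O)oc4c3)cc2cc1OC(C)=O
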